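In a one-step world, starting material and partner give target, so I follow the fraction left, the part of the charge not yet target.

| flask | starting material | partner | protic impurity | temperature | remark | time |
|---|---|---|---|---|---|---|
| birch | 0.050 M | 1.3 equiv | 0.015 M | 10 °C | run made earlier |  |
| alder | 0.050 M | 3 equiv | 0.015 M | 32 °C | run made earlier |  |
| cedar | 0.075 M | 2 equiv | 0.015 M | 10 °C | run made earlier |  |
| spring | 0.050 M | 2.00 equiv | 0.0150 M |  | at 40 °C throughout | 5.0 h |
| autumn | 0.050 M | 2.00 equiv | 0.0150 M |  | at 40 °C until 1.5 h, from then on at 0 °C | 5.0 h |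

| run | time / h | target / % |
|---|---|---|
| birch | 2.00 | 0 |
| birch | 6.00 | 0.1 |
| birch | 12.0 | 1.6 |
| birch | 20.0 | 2.0 |
| birch | 25.0 | 3.3 |
| alder | 0.500 | 1.6 |
| alder | 0.833 | 0.9 |
| alder | 1.50 | 7.4 |
| alder | 3.00 | 12.5 |
| alder | 6.00 | 26.7 |
| cedar | 6.00 | 0 |
| cedar | 12.0 | 1.5 |
| cedar | 20.0 | 4.0 |
| cedar | 25.0 | 6.7 |

(scatter of a reading: 1 percentage point)

- the winner by amount of target, in percent of the starting material charged; "neither" if no more than 2 percentage points parts them (spring / autumn / neither)
- how much target is there at the end, in percent of the starting material charged: spring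
- how much target is there at the end, in percent of the starting material charged: autumn

- the earlier runs were read with a standard deviation of 1 percentage point

1. With partner held steady, the loss is pseudo-first-order, and ln(fraction left) falls in a straight line.

2. Cedar and alder both carry 0.150 M of partner. Cedar's last reading gives a slope of 0.00277 h⁻¹, and alder's gives 0.0518 h⁻¹.

3. Warming from 10 °C to 32 °C multiplies the slope by 18.7. I extend that same factor per degree to 40 °C, which gives 0.150 h⁻¹ at alder's partner.

4. Spring has alder's charge of starting material but less partner. Scaling by equivalents leaves 60.6% at 5.0 h.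

5. The weak link is steady partner. Up to 6.00 h, birch and cedar read 0.1% or less, so I guess that protic impurity eats partner first, one for one. Mean partner, in equivalents, is then the charge, less the impurity, less half the turnover: 1.50 in spring and 2.57 in alder.

6. The reforged slope, my fraction-left rate for spring, is the hourly fall of ln(fraction left): 0.0879 h⁻¹. Spring keeps 64.4% not yet target, so I commit to 35.6% target.

7. Autumn runs warm until 1.5 h, and I use spring's rate for that stretch. For the cold hours I add cedar's slope, as a guess. That makes 13.3% for autumn, so I expect spring to win.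

The forecast also picks spring, with spring 29% (22% to 37%) and autumn 10% (6.5% to 14%): “Second-order integration with 2 equiv over 5 h gives spring ≈ 29%”. Its spring figure is lower than mine.

    starting material + partner → intermediate + by-product (k = 0.0695 M⁻¹ min⁻¹, Ea = 82.0 kJ mol⁻¹)
    partner ⇌ dormant form (K = 0.730, k = 0.00425 min⁻¹, Ea = 107 kJ mol⁻¹, ΔH = −59.0 kJ mol⁻¹)
    partner + protic impurity → quenched reagent (k = 0.242 M⁻¹ min⁻¹, Ea = 55.0 kJ mol⁻¹)
    partner + target → over-reaction product (k = 0.0239 M⁻¹ min⁻¹, Ea = 60.0 kJ mol⁻¹)
    intermediate ⇌ isomer of the product (K = 98.0, k = 0.00176 min⁻¹, Ea = 108 kJ mol⁻¹, ΔH = −82.0 kJ mol⁻¹)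
    intermediate ⇌ target (K = 1.20, k = 0.0107 min⁻¹, Ea = 88.0 kJ mol⁻¹, ΔH = −77.0 kJ mol⁻¹)
    (constants at 40 °C)

Spring ends with 23.7% target and autumn with 10.7%. Run to 1.50 h, my rate gives 12.4% target, and autumn holds 10.4% there. Run to the end, my rate leaves 64.4% of spring's charge not yet target, but spring holds 38.2% starting material, 23.3% intermediate and 23.7% target. Taken by itself, the step between intermediate and target has a relaxation half-life of 0.589 h in spring, both ways together, shorter than the 5.0 h of the run. At the end of spring, target is made 2.33 times faster than it is used up, each step taken net.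

The runs stem from a simulated flask with constants of no real substance, noise included.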